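**Strategy**

Ring C of the flavanone unit is disconnected at the O1–C2 bond, which carries the only stereocentre (C2). One enzymatic oxa-Michael closure of the free chalcone forms that bond, closes ring C and sets 2S. Ring A of the chalcone has two equivalent hydroxyls at C2' and C6' flanking the carbonyl, with the 4'-OMe on the local symmetry axis, so either oxygen gives the same 5-hydroxy-7-methoxy product. The precursor is the unprotected (E)-2',6'-dihydroxy-4'-methoxychalcone whose ring B bears 4-OH and, at C3, an apigenin unit bound through its C8. It is assembled by C8 iodination, Suzuki coupling and Claisen–Schmidt condensation under acetal (MOM) protection.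

Key step: step 9

Assumption: rotation about the C3'–C8'' biaryl bond is taken as free at room temperature (the target SMILES defines no axis), so C2 is the only stereogenic element.
Assumption: 2',6'-dihydroxy-4'-methoxyacetophenone is bought as a catalogue compound, and the isomerase is obtained by routine recombinant expression in Escherichia coli.

**Route**

Step 1
Reactants: 1 apigenin
Product: 2 5,7,4'-tri-O-(methoxymethyl)apigenin
Conditions: NaH (4 equiv), MOMCl (4 equiv), DMF, 0 °C to rt
Reagents that add atoms: chloromethyl methyl ether (MOMCl), COCCl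
Why: Williamson-type O-alkylation in which NaH ionizes all three phenols, including the chelated 5-OH, so that ring A of the flavone keeps no free hydroxyl that would steer the next halogenation to C6; acetals are chosen because they can be removed later without hydrogenolysis, which would saturate the enone.

Step 2
Reactants: 2 5,7,4'-tri-O-(methoxymethyl)apigenin
Product: 3 8-iodo-5,7,4'-tri-O-(methoxymethyl)apigenin
Conditions: NIS (1.1 equiv), DMF, rt, dark
Reagents that add atoms: N-iodosuccinimide (NIS), O=C1CCC(=O)N1I
Why: Electrophilic aromatic iodination under neutral conditions; in fully O-alkylated 5,7-dioxygenated flavones the halogen enters at C8 (ortho to O7, para to O5, and less hindered than C6, which lies between two alkoxy groups), and neutral NIS should leave the acetals intact.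

Step 3
Reactants: 4 3-bromo-4-hydroxybenzaldehyde
Product: 5 3-bromo-4-(methoxymethoxy)benzaldehyde
Conditions: K2CO3 (2 equiv), MOMCl (1.3 equiv), acetone, 0 °C to rt
Reagents that add atoms: chloromethyl methyl ether (MOMCl), COCCl
Why: Phenol O-alkylation (MOM protection) masks the 4-OH, whose phenolate would otherwise deactivate the aldehyde in the later aldol condensation, and the aldehyde is inert to K2CO3 and MOMCl.

Step 4
Reactants: 5 3-bromo-4-(methoxymethoxy)benzaldehyde
Product: 6 4-(methoxymethoxy)-3-(4,4,5,5-tetramethyl-1,3,2-dioxaborolan-2-yl)benzaldehyde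
Conditions: B2pin2 (1.2 equiv), PdCl2(dppf) (3 mol %), KOAc (3 equiv), 1,4-dioxane, 85 °C
Reagents that add atoms: bis(pinacolato)diboron (B2pin2), CC1(C)OB(OC1(C)C)B1OC(C)(C)C(C)(C)O1
Why: Miyaura borylation, in which zerovalent palladium inserts into the C–Br bond and KOAc mediates boron transfer from B2pin2; aryl aldehydes and MOM ethers are tolerated.

Step 5
Reactants: 3 8-iodo-5,7,4'-tri-O-(methoxymethyl)apigenin; 6 4-(methoxymethoxy)-3-(4,4,5,5-tetramethyl-1,3,2-dioxaborolan-2-yl)benzaldehyde
Product: 7 3-{5,7-bis(methoxymethoxy)-2-[4-(methoxymethoxy)phenyl]-4-oxo-4H-chromen-8-yl}-4-(methoxymethoxy)benzaldehyde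
Conditions: Pd(OAc)2 (5 mol %), SPhos (10 mol %), K3PO4 (3 equiv), toluene/H2O, 90 °C, argon
Reagents that add atoms: none
Why: Suzuki–Miyaura cross-coupling forms the C8–C3' biaryl bond; the bulky, electron-rich SPhos ligand is chosen because the iodide carries two ortho oxygen substituents, and the aldehyde, flavone carbonyl and MOM ethers tolerate K3PO4.

Step 6
Reactants: 8 2',6'-dihydroxy-4'-methoxyacetophenone
Product: 9 1-[4-methoxy-2,6-bis(methoxymethoxy)phenyl]ethan-1-one
Conditions: NaH (2.3 equiv), MOMCl (2.4 equiv), DMF, 0 °C to rt
Reagents that add atoms: chloromethyl methyl ether (MOMCl), COCCl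
Why: Double MOM etherification with NaH (needed for the chelated hydroxyl) leaves neither ring A hydroxyl free, so the enone made in the next step cannot close to a racemic flavanone before the enzyme step, and the symmetric substrate can give only one product.

Step 7
Reactants: 9 1-[4-methoxy-2,6-bis(methoxymethoxy)phenyl]ethan-1-one; 7 3-{5,7-bis(methoxymethoxy)-2-[4-(methoxymethoxy)phenyl]-4-oxo-4H-chromen-8-yl}-4-(methoxymethoxy)benzaldehyde
Product: 11 (E)-hexakis-O-(methoxymethyl) chalcone, via racemic aldol adduct 10 (not isolated)
Conditions: KOH (aq 40%, 5 equiv), EtOH/THF, 0 °C to rt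
Reagents that add atoms: none
Why: Claisen–Schmidt condensation in which the methyl ketone enolate adds to the non-enolizable aldehyde to give aldol 10, which loses water by E1cB elimination to the thermodynamically favoured E-enone; with every phenol masked no phenolate deactivates either partner, no oxa-Michael closure is possible, and the electron-rich 5,7-dialkoxyflavone core is a poor acceptor for hydroxide at room temperature.

Step 8
Reactants: 11 (E)-hexakis-O-(methoxymethyl) chalcone
Product: 12 (E)-3-{3-[5,7-dihydroxy-2-(4-hydroxyphenyl)-4-oxo-4H-chromen-8-yl]-4-hydroxyphenyl}-1-(2,6-dihydroxy-4-methoxyphenyl)prop-2-en-1-one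
Conditions: 3 M aq HCl, MeOH/THF, 45 °C, argon, dark; then Sephadex LH-20 (MeOH, 0.1% HCO2H) to remove any flavanone
Reagents that add atoms: none
Why: Acid-catalysed acetal cleavage (transacetalization of the six MOM groups to methanol) should run under conditions milder than those at which acid closes a 2',6'-dihydroxychalcone; the 4'-methyl ether is stable to dilute HCl and no reductive step endangers the enone.

Step 9
Reactants: 12 (E)-3-{3-[5,7-dihydroxy-2-(4-hydroxyphenyl)-4-oxo-4H-chromen-8-yl]-4-hydroxyphenyl}-1-(2,6-dihydroxy-4-methoxyphenyl)prop-2-en-1-one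
Product: 13 (2S)-5-hydroxy-2-{3-[5,7-dihydroxy-2-(4-hydroxyphenyl)-4-oxo-4H-chromen-8-yl]-4-hydroxyphenyl}-7-methoxy-2,3-dihydro-4H-chromen-4-one
Conditions: recombinant chalcone isomerase (Medicago sativa enzyme, EC 5.5.1.6, high loading), KH2PO4/K2HPO4 buffer (50 mM, pH 6.5), 10% v/v DMSO, 4 °C, argon, dark; then pH 4, EtOAc extraction, Sephadex LH-20 (MeOH, 0.1% HCO2H)
Reagents that add atoms: none
Why: The enzyme binds the enone in its s-cis conformation and polarizes the carbonyl through hydrogen bonds, a ring A phenolate (O2' or the equivalent O6') adds to Cβ in an intramolecular oxa-Michael addition, and protonation of the enolate at Cα completes the formation of O1–C2 and of ring C. The closest known reaction is the chalcone isomerase cyclization of naringenin chalcone and related 2',6'-dihydroxychalcones to (2S)-flavanones; the 4'-O-methyl group and the bulky aryl group at C3 of ring B are the new elements, so a small panel of enzymes (plant enzymes of both substrate types, the bacterial enzyme from Eubacterium ramulus, engineered variants) would be screened. Ring C closes in the 6-endo-trig mode. C2 is set by catalyst control alone: the protein exposes only the Si face of Cβ (CIP order aryl > Cα > H) to the phenolate, which gives 2S, and the substrate has no other stereocentre to interfere. The step needs enantioface selectivity over the spontaneous racemic closure, which runs through the free phenolate and is held back by pH 6.5, low temperature, short contact time and high enzyme loading; no regioselectivity is needed because the 4'-OMe lies on the C1'–C4' axis that makes the two ortho hydroxyls equivalent, and the phenols of the flavone unit cannot reach Cβ through a six-membered transition state. The unused ortho hydroxyl ends as the hydrogen-bonded 5-OH, and the mildly acidic work-up should prevent ring opening and racemization.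

**Compound list**

1 | apigenin | O=c1cc(-c2ccc(O)cc2)oc2cc(O)cc(O)c12 | starting material
2 | 5,7,4'-tri-O-(methoxymethyl)apigenin, 5,7-bis(methoxymethoxy)-2-[4-(methoxymethoxy)phenyl]-4H-chromen-4-one | O=c1cc(-c2ccc(OCOC)cc2)oc2cc(OCOC)cc(OCOC)c12 | intermediate
3 | 8-iodo-5,7,4'-tri-O-(methoxymethyl)apigenin | O=c1cc(-c2ccc(OCOC)cc2)oc2c(I)c(OCOC)cc(OCOC)c12 | intermediate
4 | 3-bromo-4-hydroxybenzaldehyde | O=Cc1ccc(O)c(Br)c1 | starting material
5 | 3-bromo-4-(methoxymethoxy)benzaldehyde | O=Cc1ccc(OCOC)c(Br)c1 | intermediate
6 | 4-(methoxymethoxy)-3-(4,4,5,5-tetramethyl-1,3,2-dioxaborolan-2-yl)benzaldehyde | O=Cc1ccc(OCOC)c(B2OC(C)(C)C(C)(C)O2)c1 | intermediate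
7 | 3-{5,7-bis(methoxymethoxy)-2-[4-(methoxymethoxy)phenyl]-4-oxo-4H-chromen-8-yl}-4-(methoxymethoxy)benzaldehyde | O=Cc1ccc(OCOC)c(-c2c(OCOC)cc(OCOC)c3c(=O)cc(-c4ccc(OCOC)cc4)oc23)c1 | intermediate
8 | 2',6'-dihydroxy-4'-methoxyacetophenone | CC(=O)c1c(O)cc(OC)cc1O | starting material
9 | 1-[4-methoxy-2,6-bis(methoxymethoxy)phenyl]ethan-1-one | CC(=O)c1c(OCOC)cc(OC)cc1OCOC | intermediate
10 | racemic aldol adduct, the 3-hydroxy-1,3-diarylpropan-1-one formed from 9 and 7 in the flask | COc1cc(OCOC)c(C(=O)CC(O)c2ccc(OCOC)c(-c3c(OCOC)cc(OCOC)c4c(=O)cc(-c5ccc(OCOC)cc5)oc34)c2)c(OCOC)c1 | intermediate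
11 | (E)-hexakis-O-(methoxymethyl) chalcone, (E)-1-[4-methoxy-2,6-bis(methoxymethoxy)phenyl]-3-(aryl)prop-2-en-1-one with the aryl group of 7 | COc1cc(OCOC)c(C(=O)/C=C/c2ccc(OCOC)c(-c3c(OCOC)cc(OCOC)c4c(=O)cc(-c5ccc(OCOC)cc5)oc34)c2)c(OCOC)c1 | intermediate
12 | (E)-2',6'-dihydroxy-4'-methoxychalcone with 4-OH and C3-(apigenin-8-yl) on ring B | COc1cc(O)c(C(=O)/C=C/c2ccc(O)c(-c3c(O)cc(O)c4c(=O)cc(-c5ccc(O)cc5)oc34)c2)c(O)c1 | intermediate
13 | (2S)-2,3-dihydroamentoflavone 7-O-methyl ether, (2S)-5-hydroxy-7-methoxyflavanone with 4'-OH and C3'-(apigenin-8-yl) on ring B | COc1cc(O)c2c(c1)O[C@H](c1ccc(O)c(-c3c(O)cc(O)c4c(=O)cc(-c5ccc(O)cc5)oc34)c1)CC2=O | target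

**Step count and risks**

Total steps: 9. Longest linear sequence: 6 (steps 1, 2, 5, 7, 8, 9; the branch through steps 3, 4, 5, 7, 8, 9 is equally long).

Steps most likely to fail:

1. Step 9. The enzyme may bind the bulky, 4'-O-methylated substrate poorly, or the substrate may precipitate from the buffer. Turnover would then fall toward the rate of the uncatalysed closure and the enantiomeric purity would be eroded. The fallback sets out from 12 and comes back at 13. Chalcone 12 is closed without selectivity (NaOAc, EtOH, reflux) to racemic flavanone F1. The enantiomers are then separated by preparative HPLC on an amylose tris(3,5-dimethylphenylcarbamate) phase with an acidified eluent (n-hexane/EtOH, 0.1% CF3CO2H), which delivers 13 directly. The unwanted (2R)-flavanone F2 is reopened with 10% aq KOH at 0 °C under argon and poured into ice-cold dilute HCl, which returns it to 12 for another pass.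

2. Step 8. Ring C may close under the acidic conditions, or the acetals next to the biaryl axis may cleave incompletely, so that a mixture of chalcone and racemic flavanone results. The fallback sets out from 11 and comes back at 12. Both processes are driven to completion (3 M aq HCl, MeOH, reflux; then NaOAc, EtOH, reflux), so that all material is collected as racemic flavanone F3. This is opened with 10% aq KOH at 0 °C under argon to the chalcone polyanion and poured into ice-cold 1 M HCl; the chalcone 12 is extracted at once and purified as in step 8.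

3. Step 5. Cross-coupling at the doubly ortho-substituted C8 may be slow, with protodeboronation of the boronate and hydrodeiodination of the iodide competing. The fallback sets out from 5 (with 3 as partner) and comes back at 7; it replaces boron by tin. Bromide 5 is stannylated with hexabutylditin (Bu3Sn)2 and Pd(PPh3)4 in toluene at 110 °C to 4-(methoxymethoxy)-3-(tributylstannyl)benzaldehyde F4. F4 is joined to iodide 3 by a copper-assisted Stille coupling (Pd(PPh3)4, CuI, CsF, DMF, 70 °C) to give 7.

**Further compounds**

F1 | step 9 | racemic flavanone (racemate of 13) | COc1cc(O)c2c(c1)OC(c1ccc(O)c(-c3c(O)cc(O)c4c(=O)cc(-c5ccc(O)cc5)oc34)c1)CC2=O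
F2 | step 9 | (2R)-flavanone (enantiomer of 13) | COc1cc(O)c2c(c1)O[C@@H](c1ccc(O)c(-c3c(O)cc(O)c4c(=O)cc(-c5ccc(O)cc5)oc34)c1)CC2=O
F3 | step 8 | racemic flavanone (racemate of 13) | COc1cc(O)c2c(c1)OC(c1ccc(O)c(-c3c(O)cc(O)c4c(=O)cc(-c5ccc(O)cc5)oc34)c1)CC2=O
F4 | step 5 | 4-(methoxymethoxy)-3-(tributylstannyl)benzaldehyde | O=Cc1ccc(OCOC)c([Sn](CCCC)(CCCC)CCCC)c1
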